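## Structural features

Locants C1–C6 (ring) and C1'–C17' (chain) are those of the target 15; benzofuran locants appear only in compound names.

- Compound 15 is a cyclohex-2-en-1-one: C1 ketone, C2=C3 alkene, C4 secondary carbinol, C5 methylene, C6 tertiary carbinol α to the ketone.
- C6 carries a seventeen-carbon chain through the methylene C1'. The chain has a secondary carbinol at C2' and an isolated (Z)-alkene at C10'=C11'.
- The three stereocentres are (4S), (6R) and (2'S). No two are adjacent: C4 and C6 are 1,3 across C5 with their hydroxyls cis on the ring, and C2' is 1,3 to C6 across C1'. All stereocontrol must therefore be relayed over a methylene.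
- Fragile groups: the γ-hydroxy enone can lose water towards an aromatic ring, and the tertiary α-ketol is prone to rearrangement. The C2' hydroxyl can close a hemiketal on C1. The (Z)-alkene excludes hydrogenation, radical conditions and undirected electrophilic oxidants.
- The real difficulty is the oxygenated quaternary C6 in a defined relation to both C4 and C2', to be reached without a long protecting-group sequence.
- The key step exploits a latent ring. The atoms O(C2')–C2'–C1'–C6–C1 form a five-membered ring once the C2' oxygen is bonded to C1. With C5 a methylene, the carbocycle then is a 2-alkyl-2,3-dihydrobenzofuran that has taken up hydrogen at C2 and C5.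
- Configurational check: the (S) centre of the dihydrobenzofuran is the (2'S) centre of 15, and oxygen delivered to C6 on the face of the five-membered ring opposite the chain gives (6R).

## Logic of the disconnections

**15 ⇒ 13 (through 14).** The C4 hydroxyl and the C2=C3 alkene are folded back into a C3–C4 epoxide (the C3–O bond is restored), and the C1 carbonyl is returned to a mixed ketal that holds the C2' oxygen on C1. The hydroxy enone is the most fragile array and should appear last. One ketal masks the ketone, the enone and the C2' hydroxyl without a protecting-group step. The forward step needs the ketal to hydrolyse faster than the epoxide opens, and the enolate at C2 to expel the C3 oxygen while the C4–O bond stays intact.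

**13 ⇒ 12.** The two C–O bonds of the epoxide are cut. The tertiary C6 hydroxyl is homoallylic to C3=C4 and can deliver oxygen to its own face, which is the cis-4,6 relation of 15. The C4 stereocentre is removed. The forward step needs a reagent that binds the tertiary hydroxyl and ignores the chain alkene.

**12 ⇒ 10 (through 11).** The C6–OH and C1–OMe bonds are cut, which leaves the tetrasubstituted enol ether C1=C6. This is the most electron-rich of the three alkenes, and its faces differ only through the C2' substituent on the five-membered ring. One stereocentre remains. The forward step needs attack anti to the chain and on the enol ether only.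

**10 ⇒ 9 (key step).** The hydrogens at C2 and C5 are removed; no skeletal bond is cut. The ring carbons of 15 map onto a benzene ring with oxygen at C1 and carbon at C6, so the whole carbocycle comes from an arene. The gain is a stable aromatic compound with one stereocentre. The forward reduction must place hydrogen only at C2 and C5 and leave the chain alkene alone.

**9 ⇒ 8.** The aryl C1–O bond is cut. Closing the furan ring at the aryl carbon leaves the C2'–O bond untouched, so the configuration is retained. An aryl ether deprotection, which a closure at C2' would require, is avoided. The forward step needs C–O coupling of a secondary alkoxide with an aryl bromide.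

**8 ⇒ 5 + 6 (through 7).** The C6–C1' bond is cut. A monosubstituted oxirane is opened only at its CH2 carbon, so a six-carbon arene and the complete chain are joined in one step with the carbinol in place. The forward step needs an ortho-bromoaryl metal that is kept cold.

**5 ⇒ 4.** No bond is cut; the single enantiomer is traced to the racemate. A sulfur-ylide epoxidation cannot give one enantiomer, so a hydrolytic kinetic resolution is built in. The cost is half of the material; the demand is the correct catalyst enantiomer.

**4 ⇒ 1 + 2 (through 3).** The C1'–C2' and C1'–O bonds are cut. Compound 1 already holds the (Z)-alkene at the right distance, and one carbon is added. The forward step must tolerate an enolisable aldehyde.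

## Other disconnections considered

**Alternative 1:** The cut is the C1–C6 ring bond, which opens the carbocycle to the acyclic keto aldehyde A1.

- *Forward key step:* a triazolium-derived carbene converts the C1 aldehyde into its enaminol, which adds 6-exo to the C6 ketone and gives A2, the 2,3-dihydro target as its 4,2'-bis-silyl ether.
- *In favour:* ring and oxygenated quaternary carbon arise in one catalytic, redox-neutral C–C bond formation. A chiral triazolium could add reagent control at C6.
- *Better than the chosen plan:* C4 and C2' arrive fixed from independent asymmetric steps, so no relay can erode them.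
- *Against:* the C6 ketone carries two CH2–CH(OSi) arms of similar size, so the facial preference is not obvious. Both arms are β-silyloxy ketones and can eliminate under the basic conditions. Aldol closure of a ketone enolate onto the aldehyde competes. A2 still needs C2–C3 dehydrogenation and desilylation next to a sensitive hydroxy enone.
- *Equal to the chosen plan:* the dehydrogenation is regiochemically unambiguous because C6 is quaternary, and both plans carry their main uncertainty at C6.
- *Comparison:* structurally, the alternative builds the ring while the chosen plan takes it from benzene. Mechanistically, a polar umpolung addition creates C6 in the key step, whereas the chosen reduction creates no stereocentre and leaves two relayed oxidations. In step economy, A1 needs two protected chiral fragments and a ketone-forming coupling, so the alternative should be longer than eight steps.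

**Alternative 2:** The cut is the C6–C1' bond, leading back to the allylic glycolate ester A3.

- *Forward key step:* LiHMDS and Me3SiCl give the chelated silyl ketene acetal, which rearranges through a chair (Ireland–Claisen). The C6–C1' bond forms as the C3'–O bond breaks, giving acid A4.
- *Better than the chosen plan:* chirality transfer from a secondary carbinol to a quaternary ether carbon through an ordered chair is more dependable for C6 than a 1,3-relay on a nearly flat ring.
- *Against:* the rearrangement consumes the chain stereocentre; C2' emerges as a masked ketone and must later be reduced to the (S)-carbinol under remote induction. The carbocycle is not formed: C2 must be introduced and the ring closed after the key step. A p-methoxybenzyl ether, two silyl ethers and an acid-labile enol ether must be carried and removed. The 2-methoxyallyl carbinol in A3 is itself a sensitive enantio-enriched intermediate.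
- *Comparison:* structurally, ring and chain are both assembled from acyclic pieces, against an arene plus a C16 aldehyde in the chosen plan. Mechanistically, a concerted pericyclic step with predictable stereochemistry stands against a reduction followed by relay. In step economy the alternative is clearly longer.

**Alternative 3:** The cut is the C6–O bond, leading back to the aromatic alkylhydroquinone A5.

- *Forward key step:* a flavin hydroperoxide in a monooxygenase of the phenol ortho-hydroxylase class transfers oxygen to the alkyl-bearing ring carbon. The dienol tautomerises to the ene-dione A6.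
- *In favour:* it mirrors a plausible biogenesis and works in water at ambient temperature, which the (Z)-alkene tolerates as well as it tolerates the chosen reduction (equal on this point).
- *Better than the chosen plan:* an active site could fix C6 absolutely in the key step. A5 is only a few steps from 5 and a dimethoxyaryl nucleophile, so step economy could be better if a suitable enzyme existed.
- *Against:* no enzyme is known for this substrate. Enzymes of this class usually need a carbonyl-bearing resorcinol for binding, so enzyme discovery or engineering would come first. Ordinary hydroxylation at the free ring positions and autoxidation to the quinone compete. A6 is a β-hydroxy ketone that can dehydrate to an alkylbenzoquinone. Its C4 carbonyl must still be reduced chemo- and stereoselectively to the cis alcohol.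
- *Comparison:* structurally, both plans see the ring as an arene; this one dearomatises by oxidation, the chosen one by reduction followed by two oxidations. Mechanistically, an electrophilic oxygen transfer sets C6 directly, against an electron-transfer reduction that sets nothing. The chosen plan uses only established reagents.

Key step: step 5

Assumption: 12 and 13 are drawn as the cis-fused anomer (C7a methoxy cis to C3a hydroxyl); this ketal carbon is not controlled and does not matter, because it becomes the C1 carbonyl of 15.

## Route

Step 1
Reactants: 1 (Z)-hexadec-9-enal; 2 trimethylsulfonium iodide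
Product: 4 rac-2-[(8Z)-pentadec-8-en-1-yl]oxirane, via dimethylsulfonium methylide 3 (not isolated)
Conditions: 2, NaH, DMSO/THF, 0 °C; then 1, 0 °C → rt
Reagents that add atoms: none
Why: Corey–Chaykovsky epoxidation: ylide 3 adds to the aldehyde and the betaine closes to the terminal oxirane with loss of dimethyl sulfide. The unconjugated (Z)-alkene is inert to the ylide; slow addition of 1 to preformed 3 limits aldol condensation; the product is racemic.

Step 2
Reactants: 4 rac-2-[(8Z)-pentadec-8-en-1-yl]oxirane
Product: 5 (S)-2-[(8Z)-pentadec-8-en-1-yl]oxirane
Conditions: (S,S)-(salen)Co(OAc) (0.5 mol%), H2O (0.55 equiv), THF, 0 °C → rt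
Reagents that add atoms: none
Why: Jacobsen hydrolytic kinetic resolution (salen = N,N'-bis(3,5-di-tert-butylsalicylidene)-1,2-cyclohexanediaminate, trivalent cobalt): the (R)-oxirane is hydrolysed to the diol and 5 remains, at most half of the material. By the usual sense of this resolution for alkyl oxiranes the (S,S) complex leaves the (S)-oxirane; this sets the later C2' centre.

Step 3
Reactants: 6 1,2-dibromobenzene; 5 (S)-2-[(8Z)-pentadec-8-en-1-yl]oxirane
Product: 8 (2S,10Z)-1-(2-bromophenyl)heptadec-10-en-2-ol, via 2-bromophenylmagnesium chloride 7 (not isolated)
Conditions: 6, i-PrMgCl·LiCl, THF, −15 °C; then CuI (10 mol%), 5, −15 → 0 °C; 1 M HCl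
Reagents that add atoms: none
Why: Bromine–magnesium exchange gives 7, kept cold to suppress benzyne formation; copper-catalysed SN2 opening of the monosubstituted oxirane then occurs at the CH2 carbon. The C–O bond of the stereocentre is not touched, so the configuration is retained.

Step 4
Reactants: 8 (2S,10Z)-1-(2-bromophenyl)heptadec-10-en-2-ol
Product: 9 (2S)-2-[(8Z)-pentadec-8-en-1-yl]-2,3-dihydro-1-benzofuran
Conditions: CuI (10 mol%), 1,10-phenanthroline (20 mol%), Cs2CO3, toluene, 110 °C
Reagents that add atoms: none
Why: Intramolecular Ullmann-type etherification: the caesium alkoxide closes the five-membered ring on the aryl bromide. The new bond is aryl C–O, so the carbinol carbon keeps its configuration and becomes C2 of the dihydrobenzofuran.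

Step 5
Reactants: 9 (2S)-2-[(8Z)-pentadec-8-en-1-yl]-2,3-dihydro-1-benzofuran
Product: 10 (2S)-2-[(8Z)-pentadec-8-en-1-yl]-2,3,4,7-tetrahydro-1-benzofuran
Conditions: Li, NH3(l), THF, t-BuOH, −78 → −33 °C; MeOH quench; aq. NaHCO3 work-up
Reagents that add atoms: none
Why: This is a Birch reduction of an alkyl aryl ether, the reaction type that converts anisoles, chromans and 2,3-dihydrobenzofurans into 1-alkoxycyclohexa-1,4-dienes. Lithium in ammonia transfers an electron to the benzene ring of 9, the radical anion is protonated by t-BuOH, a second electron gives the cyclohexadienyl anion, and this is protonated at its central carbon, para to the first site, so that the kinetic non-conjugated 1,4-diene results. The two hydrogens enter at C7 and C4 of the benzofuran (C2 and C5 of 15) because only this pattern keeps both donors, the ring oxygen on C7a and the alkyl carbon on C3a, on a double bond; the regioselectivity is thus fixed by the substitution pattern of 9. No carbon–carbon bond forms and no ring closes. No stereocentre is created, and C2 is untouched because the oxygen atom and C3 insulate it from the reduced π-system. Chemoselectivity over the chain alkene rests on the fact that an isolated cis-alkene does not accept an electron from lithium in ammonia at a useful rate and has no conjugating partner through which it could isomerise. The alcohol is present from the start so that lithium amide does not accumulate and move the new diene into conjugation, which would open the way to over-reduction. The product is an acid-labile dienol ether and is taken on after a basic work-up.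

Step 6
Reactants: 10 (2S)-2-[(8Z)-pentadec-8-en-1-yl]-2,3,4,7-tetrahydro-1-benzofuran
Product: 12 (2S,3aS,7aR)-7a-methoxy-2-[(8Z)-pentadec-8-en-1-yl]-2,3,3a,4,7,7a-hexahydro-1-benzofuran-3a-ol, via enol ether epoxide 11 (not isolated)
Conditions: m-CPBA (1.05 equiv), NaHCO3, MeOH/CH2Cl2, −40 → 0 °C
Reagents that add atoms: m-chloroperbenzoic acid, O=C(OO)c1cccc(Cl)c1; methanol, CO
Why: Peracid epoxidation of the tetrasubstituted enol ether, by far the most nucleophilic of the three alkenes, followed by methanolysis of the alkoxy epoxide at the acetal carbon. Oxygen should enter on the face of the dihydrofuran ring opposite the C2 chain, which gives the (3aS) carbinol, C6 of 15; the bicarbonate buffer prevents acid-catalysed addition of methanol to the enol ether.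

Step 7
Reactants: 12 (2S,3aS,7aR)-7a-methoxy-2-[(8Z)-pentadec-8-en-1-yl]-2,3,3a,4,7,7a-hexahydro-1-benzofuran-3a-ol
Product: 13 (2S,3aR,5S,6R,7aR)-5,6-epoxy-7a-methoxy-2-[(8Z)-pentadec-8-en-1-yl]octahydro-1-benzofuran-3a-ol
Conditions: VO(acac)2 (5 mol%), t-BuOOH (decane solution), CH2Cl2, 0 °C → rt
Reagents that add atoms: tert-butyl hydroperoxide, CC(C)(C)OO
Why: Hydroxyl-directed epoxidation: the pentavalent vanadium alkoxide of the tertiary C3a hydroxyl delivers the peroxide oxygen to the homoallylic ring alkene on its own face, which sets the cis relation of the C4 and C6 oxygens of 15. The chain (Z)-alkene has no hydroxyl within reach and should not react at a comparable rate.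

Step 8
Reactants: 13 (2S,3aR,5S,6R,7aR)-5,6-epoxy-7a-methoxy-2-[(8Z)-pentadec-8-en-1-yl]octahydro-1-benzofuran-3a-ol
Product: 15 (4S,6R)-4,6-dihydroxy-6-[(2S,10Z)-2-hydroxyheptadec-10-en-1-yl]cyclohex-2-en-1-one, via epoxy ketone 14 (not isolated)
Conditions: PPTS, acetone/H2O, rt; then Et3N, rt
Reagents that add atoms: water, O
Why: Mild acid hydrolysis of the furanoside-type mixed ketal frees the C1 ketone and the C2' hydroxyl, the ketal being expected to react faster than the deactivated epoxide. Triethylamine then forms the C2 enolate of the β,γ-epoxy ketone 14, which expels the C3 oxygen (E1cB) to give the γ-hydroxy enone; the C4–O bond is not broken, so C4 keeps its configuration.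

## Compound list

1 | (Z)-hexadec-9-enal | CCCCCC/C=C\CCCCCCCC=O | starting material
2 | trimethylsulfonium iodide | C[S+](C)C.[I-] | starting material
3 | dimethylsulfonium methylide | C[S+](C)[CH2-] | intermediate (not isolated)
4 | rac-2-[(8Z)-pentadec-8-en-1-yl]oxirane | CCCCCC/C=C\CCCCCCCC1CO1 | intermediate
5 | (S)-2-[(8Z)-pentadec-8-en-1-yl]oxirane | CCCCCC/C=C\CCCCCCC[C@H]1CO1 | intermediate
6 | 1,2-dibromobenzene | Brc1ccccc1Br | starting material
7 | 2-bromophenylmagnesium chloride | Cl[Mg]c1ccccc1Br | intermediate (not isolated)
8 | (2S,10Z)-1-(2-bromophenyl)heptadec-10-en-2-ol | CCCCCC/C=C\CCCCCCC[C@H](O)Cc1ccccc1Br | intermediate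
9 | (2S)-2-[(8Z)-pentadec-8-en-1-yl]-2,3-dihydro-1-benzofuran | CCCCCC/C=C\CCCCCCC[C@H]1Cc2ccccc2O1 | intermediate
10 | (2S)-2-[(8Z)-pentadec-8-en-1-yl]-2,3,4,7-tetrahydro-1-benzofuran | CCCCCC/C=C\CCCCCCC[C@H]1CC2=C(CC=CC2)O1 | intermediate
11 | (2S,3aS,7aS)-3a,7a-epoxy-2-[(8Z)-pentadec-8-en-1-yl]-2,3,3a,4,7,7a-hexahydro-1-benzofuran (epoxide oxygen trans to the C2 chain) | CCCCCC/C=C\CCCCCCC[C@H]1C[C@@]23CC=CC[C@@]2(O3)O1 | intermediate (not isolated)
12 | (2S,3aS,7aR)-7a-methoxy-2-[(8Z)-pentadec-8-en-1-yl]-2,3,3a,4,7,7a-hexahydro-1-benzofuran-3a-ol | CCCCCC/C=C\CCCCCCC[C@H]1C[C@@]2(O)CC=CC[C@@]2(OC)O1 | intermediate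
13 | (2S,3aR,5S,6R,7aR)-5,6-epoxy-7a-methoxy-2-[(8Z)-pentadec-8-en-1-yl]octahydro-1-benzofuran-3a-ol (epoxide cis to the 3a-hydroxyl) | CCCCCC/C=C\CCCCCCC[C@H]1C[C@@]2(O)C[C@@H]3O[C@@H]3C[C@@]2(OC)O1 | intermediate
14 | (1R,4R,6S)-4-hydroxy-4-[(2S,10Z)-2-hydroxyheptadec-10-en-1-yl]-7-oxabicyclo[4.1.0]heptan-3-one | CCCCCC/C=C\CCCCCCC[C@H](O)C[C@@]1(O)C[C@@H]2O[C@@H]2CC1=O | intermediate (not isolated)
15 | (4S,6R)-4,6-dihydroxy-6-[(2S,10Z)-2-hydroxyheptadec-10-en-1-yl]cyclohex-2-en-1-one | CCCCCC/C=C\CCCCCCC[C@H](O)C[C@@]1(O)C[C@H](O)C=CC1=O | target

## Step count and least certain steps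

Total step count: 8. Longest linear sequence: 8 steps (1 to 15); 6 enters in step 3.

**Step 5 (key step).** The likeliest failures are migration of the new diene into conjugation followed by over-reduction, reductive cleavage of the ring C–O bond, and hydrolysis or air re-aromatisation of the dienol ether during isolation. The fallback postpones the ring closure; it sets out from 5 and returns at 12. Oxirane 5 is opened with commercial 2-methoxyphenylmagnesium bromide (CuI cat., THF, −20 °C) to give (2S,10Z)-1-(2-methoxyphenyl)heptadec-10-en-2-ol F1. Birch reduction of F1 as its lithium alkoxide (Li, NH3, THF, t-BuOH) should give (2S,10Z)-1-(2-methoxycyclohexa-1,4-dien-1-yl)heptadec-10-en-2-ol F2, an open-chain methyl dienol ether with no ring ether to cleave. Buffered m-CPBA in CH2Cl2 at −40 °C then epoxidises the enol ether of F2, and the C2' hydroxyl traps the methoxy-stabilised cation to give 12 directly. Here hydrogen-bond direction from the free hydroxyl replaces the relay through the ring, so the C3a configuration of this material would have to be correlated with 12 from the main route.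

**Step 6.** The likeliest failure is poor facial selectivity, because the chain is 1,3 to the reacting carbons on a nearly flat ring. Further oxidation by excess peracid is a lesser risk. The minor C3a epimer is a diastereomer and should be separable at 12. The fallback replaces substrate control by reagent control; it sets out from 10 and returns at 12. Shi epoxidation (fructose-derived ketone catalyst in the enantiomeric form that reinforces the substrate bias, KHSO5, K2CO3, MeCN/dimethoxymethane/H2O, 0 °C) should give, after hydrolysis of the alkoxy epoxide in the aqueous medium, the lactol (2S,3aS,7aR)-2-[(8Z)-pentadec-8-en-1-yl]-2,3,3a,4,7,7a-hexahydro-1-benzofuran-3a,7a-diol F3. PPTS, MeOH and HC(OMe)3 at 0 °C then exchange the anomeric hydroxyl for methoxyl to give 12.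

**Step 7.** The likeliest failures are slow or unselective oxygen delivery from a tertiary hydroxyl crowded by the neighbouring ketal, and ionisation of the mixed ketal by the Lewis-acidic vanadium species. The fallback changes the order of events; it sets out from 12 and returns at 14. Hydrolysis of 12 before epoxidation (oxalic acid, acetone/H2O, 0 °C) should give (6S)-6-hydroxy-6-[(2S,10Z)-2-hydroxyheptadec-10-en-1-yl]cyclohex-3-en-1-one F4, in equilibrium with lactol F3, under conditions mild enough to keep the alkene out of conjugation. VO(acac)2/t-BuOOH on F4, now directed by an unencumbered α-ketol hydroxyl, should give 14, which triethylamine converts into 15 as in step 8. This order also removes the exposure of the epoxide to aqueous acid in step 8; its own risk is base- or acid-induced conjugation of the β,γ-unsaturated ketone.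

**Step 4.** The likeliest failures are incomplete coupling, loss of bromine by reduction, and oxidation of the secondary alkoxide at the metal. The fallback closes the ring at the other C–O bond with inversion; it sets out from 4 and returns at 9. Resolution of 4 with the (R,R)-(salen)Co(OAc) enantiomer gives (R)-2-[(8Z)-pentadec-8-en-1-yl]oxirane F5. Opening with 2-methoxyphenylmagnesium bromide (CuI cat., THF) gives (2R,10Z)-1-(2-methoxyphenyl)heptadec-10-en-2-ol F6. Demethylation with NaSEt in DMF at 120 °C gives 2-[(2R,10Z)-2-hydroxyheptadec-10-en-1-yl]phenol F7. Mitsunobu closure (PPh3, DIAD, THF, 0 °C → rt) then forms the C2–O bond with inversion and gives 9.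

## Further compounds

F1 | step 5 | (2S,10Z)-1-(2-methoxyphenyl)heptadec-10-en-2-ol | CCCCCC/C=C\CCCCCCC[C@H](O)Cc1ccccc1OC
F2 | step 5 | (2S,10Z)-1-(2-methoxycyclohexa-1,4-dien-1-yl)heptadec-10-en-2-ol | CCCCCC/C=C\CCCCCCC[C@H](O)CC1=C(OC)CC=CC1
F3 | step 6 | (2S,3aS,7aR)-2-[(8Z)-pentadec-8-en-1-yl]-2,3,3a,4,7,7a-hexahydro-1-benzofuran-3a,7a-diol | CCCCCC/C=C\CCCCCCC[C@H]1C[C@@]2(O)CC=CC[C@@]2(O)O1
F4 | step 7 | (6S)-6-hydroxy-6-[(2S,10Z)-2-hydroxyheptadec-10-en-1-yl]cyclohex-3-en-1-one | CCCCCC/C=C\CCCCCCC[C@H](O)C[C@@]1(O)CC=CCC1=O
F5 | step 4 | (R)-2-[(8Z)-pentadec-8-en-1-yl]oxirane | CCCCCC/C=C\CCCCCCC[C@@H]1CO1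
F6 | step 4 | (2R,10Z)-1-(2-methoxyphenyl)heptadec-10-en-2-ol | CCCCCC/C=C\CCCCCCC[C@@H](O)Cc1ccccc1OC
F7 | step 4 | 2-[(2R,10Z)-2-hydroxyheptadec-10-en-1-yl]phenol | CCCCCC/C=C\CCCCCCC[C@@H](O)Cc1ccccc1O
A1 | alternative 1 | (4R,8S,16Z)-4,8-bis[(tert-butyldimethylsilyl)oxy]-6-oxotricos-16-enal | CCCCCC/C=C\CCCCCCC[C@H](O[Si](C)(C)C(C)(C)C)CC(=O)C[C@H](O[Si](C)(C)C(C)(C)C)CCC=O
A2 | alternative 1 | (2R,4R)-4-[(tert-butyldimethylsilyl)oxy]-2-[(2S,10Z)-2-[(tert-butyldimethylsilyl)oxy]heptadec-10-en-1-yl]-2-hydroxycyclohexan-1-one | CCCCCC/C=C\CCCCCCC[C@H](O[Si](C)(C)C(C)(C)C)C[C@@]1(O)C[C@H](O[Si](C)(C)C(C)(C)C)CCC1=O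
A3 | alternative 2 | (3S,10Z)-2-methoxyheptadeca-1,10-dien-3-yl (4S)-4,5-bis[(tert-butyldimethylsilyl)oxy]-2-[(4-methoxybenzyl)oxy]pentanoate (C2 of the acid part either configuration) | CCCCCC/C=C\CCCCCC[C@H](OC(=O)C(OCc1ccc(OC)cc1)C[C@H](O[Si](C)(C)C(C)(C)C)CO[Si](C)(C)C(C)(C)C)C(OC)=C
A4 | alternative 2 | (2S,4Z,12Z)-2-[(2S)-2,3-bis[(tert-butyldimethylsilyl)oxy]propyl]-4-methoxy-2-[(4-methoxybenzyl)oxy]nonadeca-4,12-dienoic acid | OC(=O)[C@](OCc1ccc(OC)cc1)(C[C@H](O[Si](C)(C)C(C)(C)C)CO[Si](C)(C)C(C)(C)C)C/C(OC)=C/CCCCCC/C=C\CCCCCC
A5 | alternative 3 | 2-[(2S,10Z)-2-hydroxyheptadec-10-en-1-yl]benzene-1,4-diol | CCCCCC/C=C\CCCCCCC[C@H](O)Cc1cc(O)ccc1O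
A6 | alternative 3 | (5R)-5-hydroxy-5-[(2S,10Z)-2-hydroxyheptadec-10-en-1-yl]cyclohex-2-ene-1,4-dione | CCCCCC/C=C\CCCCCCC[C@H](O)C[C@@]1(O)CC(=O)C=CC1=O
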